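Start with the Z.

the same everywhere: G 14 mM; E 14 mM; L 1.4 mM
- oak: Z 12 mM (fed, over 2.5 min); run made earlier; the fed solution adds 0.25 times the starting volume
- cedar: Z 180 mM (fed, over 2.5 min); run made earlier; the fed solution adds 0.25 times the starting volume
- south-west: Z 120 mM (fed, over 2.5 min); the fed solution adds 0.25 times the starting volume; time 2.5 min
- north-east: Z 28.0 mM (fed, over 2.5 min); the fed solution adds 0.25 times the starting volume; time 2.5 min
- west: Z 8.00 mM (fed, over 2.5 min); the fed solution adds 0.25 times the starting volume; time 2.5 min
- south: Z 40.0 mM (fed, over 2.5 min); the fed solution adds 0.25 times the starting volume; time 2.5 min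

| run | time / s | D / % |
|---|---|---|
| oak | 10.0 | 0 |
| oak | 15.0 | 0 |
| oak | 30.0 | 0.8 |
| oak | 60.0 | 1.0 |
| oak | 120 | 3.3 |
| cedar | 10.0 | 0.4 |
| cedar | 25.0 | 1.8 |
| cedar | 50.0 | 6.1 |
| cedar | 80.0 | 11.9 |
| cedar | 120 | 17.4 |

(readings scatter by 0.5 percentage points)

- L is single-handed; G and E are mirror images of each other, charged as a racemate, each of them at the stated concentration
- charges are per starting volume, the dose included; the dosed solution carries all of it
- candidate steps: D <-> Q; L + E <-> X; L + G <-> J; Z + J -> L + D; Z + X -> L + Q

1. all flasks from highest to lowest amount of D, in percent of the G and E together charged, at 2.5 min (south-west / north-east / west / south)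
2. the amount of D, in percent of the G and E together charged of the flask you put first, at 2.5 min
3. the amount of D, in percent of the G and E together charged of the flask you put last, at 2.5 min

1. Z is what these recipes vary, so we follow one quantity, the catch: D present at the end of the feed, in mM, per mM of Z charged. A rate proportional to the Z fed so far, all else held, makes D grow as the square of time, which lets us scale an early reading to 2.5 min.

2. The first way uses oak. Its reading of 3.3% at 120 s, scaled by the square of time, gives a catch of 12.0%.

3. The second way uses cedar, a different charge, read when 30.0 mM of its Z had been fed. Its reading of 1.8% at 25.0 s gives 10.1%. With a scatter of 0.5 percentage points on such small readings, the two agree, and we take their mean, 11.1%, as the low-feed catch.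

4. Cedar's late reading parts from them: 17.4% at 120 s would scale to a catch of 4.23%. The scaling is what cheats here. From 80.0 s to 120 s it demands a factor of 2.25, but the readings rose by a smaller factor, 1.46. So we continue cedar's last slope in a straight line instead, which gives 21.5% of D and a catch of 3.35%.

5. We treat the loss of catch as a correction to the low-feed value: catch = low-feed catch / (1 + charge / knee). The knee, the charge in that denominator, comes from cedar's end as 78.2 mM.

6. D still rises with charge under this rule, so our order runs from south-west down to west. Our reckoning gives south-west 18.7% and west 2.87%.

7. The forecast gives south-west > south > north-east > west, with 19% and 3.2%, on the ground of “D rising with Z charge, but less than proportionally”. Our order is the same, and our values lie slightly lower.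

8. The flasks give south-west > south > north-east > west, with 19.3% in south-west and 2.50% in west.

    D ⇌ Q (k = 0.00748 s⁻¹)
    L + E ⇌ X (K = 183 M⁻¹, k = 18.9 M⁻¹ s⁻¹)
    L + G ⇌ J (K = 16.0 M⁻¹, k = 17.7 M⁻¹ s⁻¹)
    Z + J → L + D (k = 24.4 M⁻¹ s⁻¹)
    Z + X → L + Q (k = 0.556 M⁻¹ s⁻¹)

In south-west at 2.50 min, 92.0% of the charged Z still stood in the flask, and Z, charged above G and E together, was not the limiting reagent there. The catch of south-west is 4.50%. A further flask, west with 32 mM of Z, tests the knee of 78.2 mM: the rule gives it 8.97% of D, and the flask holds 8.18%.

The numbers in the tables come from a simulation with made-up constants; the scatter is artificial.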